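**Plan**

- The retrosynthesis first removes three MOM ethers, then cuts ring C at O1–C8a and C4–C4a. This gives a hexasubstituted benzyne of ring A and the enolate of an α-formyl arylacetate that carries C2, C3, C4 and ring B.
- Enabling feature: the ether oxygen O1 (on C8a) and the carbonyl carbon C4 (on C4a) are ortho substituents of the fully substituted ring A, so an aryne across C4a–C8a can take up both. The C5 oxygen next to C4a decides which end of the aryne receives oxygen.
- Forward: ring A is completed first. Phloroglucinol is C-diprenylated, and one hydroxyl becomes a carbamate that directs silylation and is later exchanged for triflate. Ring B comes in with the formyl ester.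
- Ring C is closed last by the aryne annulation, and acid then frees the three phenols.
- The target has no stereocentre; the C2=C3 double bond is fixed within ring C.

Key step: step 10

Remark: compound 13 is drawn as the aldehyde but exists and reacts as its enol or enolate, so its α-carbon is not treated as a stereocentre.

**Route**

Step 1
Reactants: 1 phloroglucinol; 2 prenyl bromide
Product: 3 2,4-bis(3-methylbut-2-en-1-yl)benzene-1,3,5-triol
Conditions: 2 (2.1 equiv), KOH aq., 0 °C to rt
Reagents that add atoms: none
Why: In water the phloroglucinol phenoxide is alkylated on carbon by the allylic bromide (C-alkylation of an ambident phenolate), and two equivalents should give the 2,4-dialkylated triol as a separable component beside the mono- and trialkylated ones.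

Step 2
Reactants: 3 2,4-bis(3-methylbut-2-en-1-yl)benzene-1,3,5-triol
Product: 4 3,5-dihydroxy-2,4-bis(3-methylbut-2-en-1-yl)phenyl N,N-diethylcarbamate
Conditions: NaH (1.0 equiv), THF, 0 °C; Et2NCOCl (1.0 equiv), 0 °C to rt
Reagents that add atoms: N,N-diethylcarbamoyl chloride, CCN(CC)C(Cl)=O
Why: O-Carbamoylation of the mono-phenoxide should occur at one of the two equivalent hydroxyls that have a free ortho position, because the third hydroxyl lies between two prenyl groups, and one equivalent of reagent limits double acylation.

Step 3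
Reactants: 4 3,5-dihydroxy-2,4-bis(3-methylbut-2-en-1-yl)phenyl N,N-diethylcarbamate
Product: 5 3,5-bis(methoxymethoxy)-2,4-bis(3-methylbut-2-en-1-yl)phenyl N,N-diethylcarbamate
Conditions: NaH, MOMCl, DMF, 0 °C to rt
Reagents that add atoms: chloromethyl methyl ether, COCCl
Why: Williamson-type O-alkylation of both remaining phenoxides with chloromethyl methyl ether is standard, and the diethylcarbamate is inert to NaH.

Step 4
Reactants: 5 3,5-bis(methoxymethoxy)-2,4-bis(3-methylbut-2-en-1-yl)phenyl N,N-diethylcarbamate
Product: 7 3,5-bis(methoxymethoxy)-2,4-bis(3-methylbut-2-en-1-yl)-6-(trimethylsilyl)phenyl N,N-diethylcarbamate, via ortho-lithiated carbamate 6 (not isolated)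
Conditions: s-BuLi, TMEDA, THF, −78 °C; TMSCl, −78 °C to rt
Reagents that add atoms: chlorotrimethylsilane, C[Si](C)(C)Cl
Why: Directed ortho-metalation: the only ring hydrogen lies between the carbamate, the strongest oxygen-based directing group, and a MOM ether, so deprotonation at −78 °C should be fast and site-specific, and silylation at that temperature forestalls the anionic Fries shift.

Step 5
Reactants: 7 3,5-bis(methoxymethoxy)-2,4-bis(3-methylbut-2-en-1-yl)-6-(trimethylsilyl)phenyl N,N-diethylcarbamate
Product: 8 3,5-bis(methoxymethoxy)-2,4-bis(3-methylbut-2-en-1-yl)-6-(trimethylsilyl)phenol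
Conditions: LiAlH4, THF, 0 °C to reflux; aq. potassium sodium tartrate
Reagents that add atoms: none
Why: Hydride reduction of an aryl carbamate releases the phenoxide and N,N-diethylmethylamine under conditions to which MOM ethers, trisubstituted alkenes and the aryl–silicon bond are inert.

Step 6
Reactants: 8 3,5-bis(methoxymethoxy)-2,4-bis(3-methylbut-2-en-1-yl)-6-(trimethylsilyl)phenol
Product: 9 3,5-bis(methoxymethoxy)-2,4-bis(3-methylbut-2-en-1-yl)-6-(trimethylsilyl)phenyl trifluoromethanesulfonate
Conditions: Tf2O, pyridine, CH2Cl2, −78 to 0 °C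
Reagents that add atoms: trifluoromethanesulfonic anhydride, O=S(=O)(OS(=O)(=O)C(F)(F)F)C(F)(F)F
Why: O-Sulfonylation of an ortho-silylphenol with triflic anhydride and pyridine is the standard last step to ortho-silylaryl triflates and leaves acetals and alkenes untouched at low temperature.

Step 7
Reactants: 10 4-bromo-3-methoxyphenol
Product: 11 1-bromo-2-methoxy-4-(methoxymethoxy)benzene
Conditions: MOMCl, iPr2NEt, CH2Cl2, 0 °C to rt
Reagents that add atoms: chloromethyl methyl ether, COCCl
Why: MOM protection of an unhindered phenol under amine base is routine and gives the same protecting group as on ring A.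

Step 8
Reactants: 11 1-bromo-2-methoxy-4-(methoxymethoxy)benzene
Product: 12 methyl 2-[2-methoxy-4-(methoxymethoxy)phenyl]acetate
Conditions: BrCH2CO2Me, Zn dust, TMSCl (cat.), THF, 40 °C; then 11, Pd2(dba)3 (cat.), XPhos (cat.), THF, 65 °C
Reagents that add atoms: methyl bromoacetate, COC(=O)CBr
Why: Palladium-catalysed Negishi-type coupling of a Reformatsky zinc enolate with an aryl bromide (α-arylation of an acetate) tolerates ortho-alkoxy groups and acetals and needs no strong base.

Step 9
Reactants: 12 methyl 2-[2-methoxy-4-(methoxymethoxy)phenyl]acetate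
Product: 13 methyl 2-[2-methoxy-4-(methoxymethoxy)phenyl]-3-oxopropanoate
Conditions: NaH, HCO2Me, THF, 0 °C to rt; AcOH to pH 5
Reagents that add atoms: methyl formate, COC=O
Why: Crossed Claisen condensation with methyl formate, driven by formation of the stabilised sodium enolate, is the standard formylation of arylacetates, and mild acidification keeps the MOM ether.

Step 10
Reactants: 9 3,5-bis(methoxymethoxy)-2,4-bis(3-methylbut-2-en-1-yl)-6-(trimethylsilyl)phenyl trifluoromethanesulfonate; 13 methyl 2-[2-methoxy-4-(methoxymethoxy)phenyl]-3-oxopropanoate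
Product: 15 5,7-bis(methoxymethoxy)-3-[2-methoxy-4-(methoxymethoxy)phenyl]-6,8-bis(3-methylbut-2-en-1-yl)-4H-chromen-4-one, via bis(methoxymethoxy)diprenylbenzyne 14 (not isolated)
Conditions: 13 (1.0 equiv), 9 (1.3 equiv), CsF (4 equiv), THF, 65 °C
Reagents that add atoms: none
Why: Proposed new method: fluoride removes the silyl group of 9 and triflate leaves to give aryne 14, the cesium enolate of 13 adds through its formyl oxygen at C8a, and the aryl anion thus placed at C4a attacks the neighbouring methyl ester and expels methoxide, so that O1–C8a and C4–C4a form in one operation. The closest known reaction type is the fluoride-induced annulation of arynes with salicylate esters to xanthones, of which this is the vinylogous case without the benzo ring. The pyranone ring closes by a 6-exo-trig addition–elimination of the aryl anion at the ester carbonyl, and no stereocentre is formed. Three selectivities are needed: addition of oxygen at the aryne carbon remote from the C5 MOM ether, which that ether enforces by polarising the aryne and stabilising the carbanion next to it; oxygen rather than carbon attack of the ambident enolate, which the fully substituted, aryl-bearing α-carbon and the prenyl-flanked aryne carbon favour on steric grounds; and a cis relation of aryloxy group and ester across the new enol ether, which the cesium-bridged U-shaped enolate in THF should provide. THF is preferred to acetonitrile because it offers the aryl anion no proton before it reaches the ester.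

Step 11
Reactants: 15 5,7-bis(methoxymethoxy)-3-[2-methoxy-4-(methoxymethoxy)phenyl]-6,8-bis(3-methylbut-2-en-1-yl)-4H-chromen-4-one
Product: 16 5,7-dihydroxy-3-(4-hydroxy-2-methoxyphenyl)-6,8-bis(3-methylbut-2-en-1-yl)-4H-chromen-4-one
Conditions: HCl (3 M), MeOH, 50 °C
Reagents that add atoms: none
Why: Acid-catalysed transacetalisation in methanol removes all three MOM ethers, the usual final step for prenylated flavonoids, and the mild temperature limits cyclisation of a prenyl group onto a neighbouring hydroxyl.

**Compound list**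

1 | phloroglucinol | Oc1cc(O)cc(O)c1 | starting material
2 | prenyl bromide (1-bromo-3-methylbut-2-ene) | CC(C)=CCBr | starting material
3 | 2,4-bis(3-methylbut-2-en-1-yl)benzene-1,3,5-triol | Oc1cc(O)c(CC=C(C)C)c(O)c1CC=C(C)C | intermediate
4 | 3,5-dihydroxy-2,4-bis(3-methylbut-2-en-1-yl)phenyl N,N-diethylcarbamate | CCN(CC)C(=O)Oc1cc(O)c(CC=C(C)C)c(O)c1CC=C(C)C | intermediate
5 | 3,5-bis(methoxymethoxy)-2,4-bis(3-methylbut-2-en-1-yl)phenyl N,N-diethylcarbamate | CCN(CC)C(=O)Oc1cc(OCOC)c(CC=C(C)C)c(OCOC)c1CC=C(C)C | intermediate
6 | [2-(diethylcarbamoyloxy)-4,6-bis(methoxymethoxy)-3,5-bis(3-methylbut-2-en-1-yl)phenyl]lithium | [Li]c1c(OC(=O)N(CC)CC)c(CC=C(C)C)c(OCOC)c(CC=C(C)C)c1OCOC | intermediate (not isolated)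
7 | 3,5-bis(methoxymethoxy)-2,4-bis(3-methylbut-2-en-1-yl)-6-(trimethylsilyl)phenyl N,N-diethylcarbamate | CCN(CC)C(=O)Oc1c([Si](C)(C)C)c(OCOC)c(CC=C(C)C)c(OCOC)c1CC=C(C)C | intermediate
8 | 3,5-bis(methoxymethoxy)-2,4-bis(3-methylbut-2-en-1-yl)-6-(trimethylsilyl)phenol | C[Si](C)(C)c1c(O)c(CC=C(C)C)c(OCOC)c(CC=C(C)C)c1OCOC | intermediate
9 | 3,5-bis(methoxymethoxy)-2,4-bis(3-methylbut-2-en-1-yl)-6-(trimethylsilyl)phenyl trifluoromethanesulfonate | C[Si](C)(C)c1c(OS(=O)(=O)C(F)(F)F)c(CC=C(C)C)c(OCOC)c(CC=C(C)C)c1OCOC | intermediate
10 | 4-bromo-3-methoxyphenol | COc1cc(O)ccc1Br | starting material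
11 | 1-bromo-2-methoxy-4-(methoxymethoxy)benzene | COCOc1ccc(Br)c(OC)c1 | intermediate
12 | methyl 2-[2-methoxy-4-(methoxymethoxy)phenyl]acetate | COC(=O)Cc1ccc(OCOC)cc1OC | intermediate
13 | methyl 2-[2-methoxy-4-(methoxymethoxy)phenyl]-3-oxopropanoate (enol tautomer predominant) | COC(=O)C(C=O)c1ccc(OCOC)cc1OC | intermediate
14 | 3,5-bis(methoxymethoxy)-4,6-bis(3-methylbut-2-en-1-yl)benzyne | COCOC1=C(CC=C(C)C)C(OCOC)=C(CC=C(C)C)C#C1 | intermediate (not isolated)
15 | 5,7-bis(methoxymethoxy)-3-[2-methoxy-4-(methoxymethoxy)phenyl]-6,8-bis(3-methylbut-2-en-1-yl)-4H-chromen-4-one | COc1cc(OCOC)ccc1-c1coc2c(CC=C(C)C)c(OCOC)c(CC=C(C)C)c(OCOC)c2c1=O | intermediate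
16 | 5,7-dihydroxy-3-(4-hydroxy-2-methoxyphenyl)-6,8-bis(3-methylbut-2-en-1-yl)-4H-chromen-4-one | COc1cc(O)ccc1-c1coc2c(CC=C(C)C)c(O)c(CC=C(C)C)c(O)c2c1=O | target

**Step count**

Total: 11 steps. Longest linear sequence: 8 steps (steps 1 to 6, then 10 and 11); the ring B branch (steps 7 to 9) joins at step 10.

**Steps most likely to fail**

1. Step 10 (proposed new method). Four processes can divert the aryne:
   - carbon attack of the enolate followed by formyl transfer to the aryl anion;
   - oxygen attack from the enolate rotamer that has oxygen trans to the ester, after which the aryl anion is protonated instead of acylated;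
   - addition with reversed orientation at the hindered, prenyl-flanked carbon;
   - ene reaction of the aryne with a prenyl group.

   Fallback by known chemistry, setting out from 12 and 1 and returning at 16. Ester and MOM ether of 12 are hydrolysed with aqueous HCl in dioxane to 2-(4-hydroxy-2-methoxyphenyl)acetic acid F1. F1 acylates phloroglucinol 1 in BF3·OEt2 at 80 °C (Friedel–Crafts acylation) to the deoxybenzoin 2-(4-hydroxy-2-methoxyphenyl)-1-(2,4,6-trihydroxyphenyl)ethanone F2. C-Prenylation of this acylphloroglucinol with 2 in aqueous KOH gives 2-(4-hydroxy-2-methoxyphenyl)-1-[2,4,6-trihydroxy-3,5-bis(3-methylbut-2-en-1-yl)phenyl]ethanone F3. N,N-Dimethylformamide dimethyl acetal in THF then supplies C2 and closes ring C onto either of the two equivalent ortho hydroxyls to give 16.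

2. Step 2. Acylation may run on to the bis-carbamate or touch the hindered hydroxyl, and the material balance then erodes early.

   Fallback that replaces statistical acylation by directing-group control (it also avoids the aqueous C-alkylation of step 1), setting out from 1 and returning at 7. Phloroglucinol 1 is protected with two equivalents of MOMCl and iPr2NEt to 3,5-bis(methoxymethoxy)phenol F4 and carbamoylated (NaH, Et2NCOCl) to 3,5-bis(methoxymethoxy)phenyl N,N-diethylcarbamate F5. Ortho-lithiation (s-BuLi, TMEDA, −78 °C), transmetalation with CuBr·SMe2 and alkylation with 2 give 3,5-bis(methoxymethoxy)-2-(3-methylbut-2-en-1-yl)phenyl N,N-diethylcarbamate F6. A second carbamate-directed lithiation and TMSCl give 3,5-bis(methoxymethoxy)-2-(3-methylbut-2-en-1-yl)-6-(trimethylsilyl)phenyl N,N-diethylcarbamate F7. A third lithiation at the last ring hydrogen, between the two MOM ethers, followed by the same copper-mediated prenylation with 2, gives 7.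

3. Step 5. The carbamate, flanked by silyl and prenyl groups, may resist hydride delivery, or the aryl–silicon bond may be lost under forcing conditions.

   Fallback that cleaves the carbamate before silicon is introduced and brings silicon in from oxygen, setting out from 5 and returning at 9. LiAlH4 reduces the less hindered carbamate of 5 to 3,5-bis(methoxymethoxy)-2,4-bis(3-methylbut-2-en-1-yl)phenol F8. NBS in CH2Cl2 at −78 °C brominates the only free ring position to 2-bromo-3,5-bis(methoxymethoxy)-4,6-bis(3-methylbut-2-en-1-yl)phenol F9. Hexamethyldisilazane gives [2-bromo-3,5-bis(methoxymethoxy)-4,6-bis(3-methylbut-2-en-1-yl)phenoxy]trimethylsilane F10. n-BuLi at −100 °C effects bromine–lithium exchange and 1,3-migration of silicon from oxygen to carbon (retro-Brook rearrangement), and the lithium phenoxide is trapped with Tf2O to give 9.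

**Further compounds**

F1 | step 10 | 2-(4-hydroxy-2-methoxyphenyl)acetic acid | COc1cc(O)ccc1CC(=O)O
F2 | step 10 | 2-(4-hydroxy-2-methoxyphenyl)-1-(2,4,6-trihydroxyphenyl)ethanone | COc1cc(O)ccc1CC(=O)c1c(O)cc(O)cc1O
F3 | step 10 | 2-(4-hydroxy-2-methoxyphenyl)-1-[2,4,6-trihydroxy-3,5-bis(3-methylbut-2-en-1-yl)phenyl]ethanone | COc1cc(O)ccc1CC(=O)c1c(O)c(CC=C(C)C)c(O)c(CC=C(C)C)c1O
F4 | step 2 | 3,5-bis(methoxymethoxy)phenol | COCOc1cc(O)cc(OCOC)c1
F5 | step 2 | 3,5-bis(methoxymethoxy)phenyl N,N-diethylcarbamate | CCN(CC)C(=O)Oc1cc(OCOC)cc(OCOC)c1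
F6 | step 2 | 3,5-bis(methoxymethoxy)-2-(3-methylbut-2-en-1-yl)phenyl N,N-diethylcarbamate | CCN(CC)C(=O)Oc1cc(OCOC)cc(OCOC)c1CC=C(C)C
F7 | step 2 | 3,5-bis(methoxymethoxy)-2-(3-methylbut-2-en-1-yl)-6-(trimethylsilyl)phenyl N,N-diethylcarbamate | CCN(CC)C(=O)Oc1c([Si](C)(C)C)c(OCOC)cc(OCOC)c1CC=C(C)C
F8 | step 5 | 3,5-bis(methoxymethoxy)-2,4-bis(3-methylbut-2-en-1-yl)phenol | COCOc1cc(O)c(CC=C(C)C)c(OCOC)c1CC=C(C)C
F9 | step 5 | 2-bromo-3,5-bis(methoxymethoxy)-4,6-bis(3-methylbut-2-en-1-yl)phenol | COCOc1c(Br)c(O)c(CC=C(C)C)c(OCOC)c1CC=C(C)C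
F10 | step 5 | [2-bromo-3,5-bis(methoxymethoxy)-4,6-bis(3-methylbut-2-en-1-yl)phenoxy]trimethylsilane | COCOc1c(Br)c(O[Si](C)(C)C)c(CC=C(C)C)c(OCOC)c1CC=C(C)C
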